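Late in each earlier run, at 90.0 s, the solid substrate has lost 59.9%, 15.1% and 28.8% of its own charge in the autumn, spring and midnight runs. Rescaled to the flask's charge, those losses read 29.9%, 30.2% and 28.8%. That is nearly one amount, zero order in the solid, even with twice the catalyst at midnight.

| flask | solid substrate | catalyst | remark | time |
|---|---|---|---|---|
| autumn | 0.050 M | 5 mM | run made earlier |  |
| spring | 0.20 M | 5 mM | run made earlier |  |
| midnight | 0.10 M | 10 mM | run made earlier |  |
| flask | 0.10 M | 5.0 mM |  | 2.0 min |

| run | time / s | solid substrate / % | product / % | intermediate / % |
|---|---|---|---|---|
| autumn | 10.0 | 91.4 | 0.5 | 0 |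
| autumn | 15.0 | 88.1 | 1.0 | 1.1 |
| autumn | 25.0 | 77.6 | 0 | 6.2 |
| autumn | 50.0 | 64.5 | 6.3 | 13.3 |
| autumn | 90.0 | 40.1 | 21.0 | 22.1 |
| spring | 10.0 | 97.5 | 0 | 0.1 |
| spring | 25.0 | 95.8 | 0 | 1.3 |
| spring | 40.0 | 92.2 | 2.1 | 2.6 |
| spring | 60.0 | 90.2 | 0 | 3.4 |
| spring | 90.0 | 84.9 | 4.7 | 5.0 |
| midnight | 20.0 | 90.8 | 0.2 | 1.5 |
| midnight | 40.0 | 82.5 | 3.6 | 6.3 |
| midnight | 60.0 | 77.4 | 6.8 | 5.1 |
| midnight | 80.0 | 73.0 | 12.5 | 6.9 |
| midnight | 90.0 | 71.2 | 14.6 | 7.1 |

(standard deviation of a reading: 1 percentage point)

- as a solid, counted per litre of solution: solid substrate
- the earlier runs were read with a standard deviation of 1 percentage point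
- on the list of suspects stand: starting material -> intermediate; catalyst + intermediate -> catalyst + product; solid substrate <-> starting material
- at the start none of the solid substrate is in solution
- what has only dissolved of solid substrate counts as not reacted
- the reaction counts as stopped when no species that holds the solid substrate changes by six tenths of a point or more over the second half of the time

- at 2.0 min, what has stopped the reaction, if anything has (for what has run out or reacted, a solid counts together with what of it has only dissolved) (no working catalyst is left / all of the solid substrate has reacted / it is still moving / forward and back rates have come level)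
- part of the solid substrate that has turned into other species by 2.0 min (what has only dissolved does not count)
- how much product there is at 2.0 min, in percent of the solid substrate charged
- how much intermediate there is at 2.0 min, in percent of the solid substrate charged

You must decide how to read this flask at 2.0 min: as finished, or as still moving.

Call the mean of those losses per unit time the draw: 0.198 /min, the fraction of the flask's charge leaving the solid each minute, as read. A mean hides a curve. The autumn run's last two readings give 0.183 /min, and using that slope beyond 90.0 s lowers my figure by 0.733%, against a scatter of 1 percentage point.

By 2.0 min the draw takes 39.5% of this flask's charge, less than the whole, so on this reckoning solid substrate remains. What the last readings leave unaccounted, the charge minus solid substrate, product and intermediate, I take for starting material in solution; rescaled and averaged, it puts 8.77% of this flask's charge there, so I reckon 30.7% converted. My decision: keep the recipe and read the flask as moving.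

The forecast says it is still moving, with conversion 30.5%, product 18.2% and intermediate 12.3%, on the ground “So dissolution is saturation-limited”.

At 2.0 min the flask gives: it is still moving, with conversion 29.6%, product 16.8% and intermediate 12.8%.

    starting material → intermediate (k = 0.0300 /s)
    catalyst + intermediate → catalyst + product (k = 3.79 /M/s)
    solid substrate ⇌ starting material, rate k3*(cs3 - [starting material]) while solid is left; crystals form when [starting material] > cs3 (solubility = 18.0 mM, k = 0.0333 /s)

Solid substrate stands at 60.9% in the flask, a loss of 39.1% against the drawn 39.5%. Now take the neighbouring flask, charged with 0.040 M and otherwise the same. On that charge the draw reckons to 98.8% by 2.0 min; taking off the dissolved part, 21.9% of that charge, leaves 76.9% converted. The neighbouring flask gives 74.0%, with 2.34% still solid and 23.7% dissolved as starting material.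

All runs are simulated with constants of no real substance; the scatter is artificial.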